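**Plan**

- Enabling feature: in the furan-2(5H)-one ring (O1, C2 carbonyl, C3, C4, C5) the beta carbon C4 carries only hydrogen and the single stereocentre C5 (S) is bonded to O1. The C2–C5 unit is therefore an isomer of a 2,4-disubstituted buta-2,3-dienoic acid, and a chiral allene axis can stand in for C5.
- Retrosynthetic cuts: O1–C5 first (lactone to the aS allenoic acid), then C3–C4 (allene to an alpha-diazo ester holding C2, C3 and the six-carbon arm, plus a terminal alkyne holding C4, C5 and the five-carbon arm). Each arm goes back to a gem-dimethyl olefin.
- Forward order: the two linear halves, each ending in an E allylic acetate, are built separately and joined at C3–C4 to an open-chain allenoate. The ester is then unmasked, and the only ring is closed last through the O1–C5 bond.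
- Stereochemistry: both E olefins come from SeO2 oxidation of the E-methyl group of a prenyl terminus. The aS axis comes from a chiral copper/guanidinium catalyst, and C5 (S) from axis-to-centre transfer in the silver-catalysed closure.

Key step: step 10

Remark on the ester: the carboxyl group is carried as a 2-(trimethylsilyl)ethyl ester. A tert-butyl ester would need acid or a silyl triflate for removal, and under those conditions the prenyl-type allylic acetate of the five-carbon arm can ionise. Fluoride unmasking followed by AgNO3 closure is an established pairing for allenoates.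

Remark on the catalyst: the sense of axial induction cannot be predicted for this alkyne. A pilot run settles which enantiomer of the pipecolic catalyst is taken. Catalyst-bound turnover species are described in the Why lines and are not counted as compounds.

**Route**

Step 1
Reactants: 1 prenyl acetate (3-methylbut-2-en-1-yl acetate)
Product: 2 (E)-4-hydroxy-3-methylbut-2-en-1-yl acetate
Conditions: SeO2 (0.3 equiv), tBuOOH (2 equiv), salicylic acid (0.1 equiv), CH2Cl2, 0 °C to rt; minor enal removed by chromatography
Reagents that add atoms: selenium dioxide, O=[Se]=O (hands over the hydroxyl oxygen); tert-butyl hydroperoxide, CC(C)(C)OO (terminal oxidant that restores it)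
Why: Catalytic SeO2 allylic oxidation (ene reaction, then 2,3-sigmatropic shift of the allylseleninic acid) attacks the methyl group cis to the vinylic hydrogen of a gem-dimethyl olefin, which fixes the E geometry of the new allylic alcohol while the acetate is inert.

Step 2
Reactants: 2 (E)-4-hydroxy-3-methylbut-2-en-1-yl acetate
Product: 3 (E)-4-bromo-3-methylbut-2-en-1-yl acetate
Conditions: CBr4, PPh3, CH2Cl2, 0 °C
Reagents that add atoms: carbon tetrabromide, BrC(Br)(Br)Br
Why: Appel bromination displaces the alkoxyphosphonium group at the primary carbon in SN2 fashion, so the olefin should keep both its position and its E geometry.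

Step 3
Reactants: 3 (E)-4-bromo-3-methylbut-2-en-1-yl acetate; 4 trimethylsilylacetylene
Product: 5 (E)-3-methyl-6-(trimethylsilyl)hex-2-en-5-yn-1-yl acetate
Conditions: CuI (20 mol %), NaI (20 mol %), K2CO3 (1.5 equiv), DMF, rt
Reagents that add atoms: none
Why: Copper acetylide allylation of a terminal alkyne with a primary allylic halide substitutes the unhindered CH2 terminus in SN2 fashion, the silyl cap prevents a second allylation, and anhydrous carbonate leaves the acetate and the E olefin alone.

Step 4
Reactants: 5 (E)-3-methyl-6-(trimethylsilyl)hex-2-en-5-yn-1-yl acetate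
Product: 6 (E)-3-methylhex-2-en-5-yn-1-yl acetate
Conditions: Bu4NF (1.1 equiv), AcOH (1.2 equiv), THF, 0 °C; careful concentration (volatile product)
Reagents that add atoms: none
Why: Fluoride protodesilylation of an alkynylsilane, buffered with acetic acid so that the medium stays non-basic, should free the terminal alkyne without acetate loss or migration of the doubly activated methylene into an allene.

Step 5
Reactants: 7 5-bromo-2-methylpent-2-ene
Product: 8 (E)-5-bromo-2-methylpent-2-en-1-ol
Conditions: SeO2 (0.3 equiv), tBuOOH (2 equiv), salicylic acid (0.1 equiv), CH2Cl2, 0 °C to rt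
Reagents that add atoms: selenium dioxide, O=[Se]=O (hands over the hydroxyl oxygen); tert-butyl hydroperoxide, CC(C)(C)OO (terminal oxidant that restores it)
Why: The same catalytic SeO2 allylic oxidation again selects the E-methyl group of the gem-dimethyl terminus, and the remote primary bromide is inert to the oxidant.

Step 6
Reactants: 8 (E)-5-bromo-2-methylpent-2-en-1-ol
Product: 9 (E)-5-bromo-2-methylpent-2-en-1-yl acetate
Conditions: Ac2O, pyridine, DMAP (cat.), CH2Cl2, 0 °C
Reagents that add atoms: acetic anhydride, CC(=O)OC(C)=O
Why: DMAP-catalysed O-acetylation of a primary allylic alcohol is fast at 0 °C, well ahead of any quaternisation of the primary bromide.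

Step 7
Reactants: 10 tert-butyl acetoacetate; 11 2-(trimethylsilyl)ethanol
Product: 12 2-(trimethylsilyl)ethyl acetoacetate
Conditions: toluene, 110 °C, tBuOH distilled off
Reagents that add atoms: none
Why: Thermal transacetoacetylation: tert-butyl acetoacetate loses tert-butanol to give acetylketene, which the primary alcohol traps as the new beta-keto ester.

Step 8
Reactants: 9 (E)-5-bromo-2-methylpent-2-en-1-yl acetate; 12 2-(trimethylsilyl)ethyl acetoacetate (1.5 equiv)
Product: 13 2-(trimethylsilyl)ethyl (E)-7-acetoxy-2-acetyl-6-methylhept-5-enoate (racemic at C2)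
Conditions: K2CO3, NaI (10 mol %), acetone, reflux
Reagents that add atoms: none
Why: Acetoacetic ester alkylation, in which the soft enolate displaces the iodide-exchanged primary halide by SN2, with excess keto ester curbing dialkylation; the new centre is of no consequence because the next step erases it.

Step 9
Reactants: 13 2-(trimethylsilyl)ethyl (E)-7-acetoxy-2-acetyl-6-methylhept-5-enoate
Product: 14 2-(trimethylsilyl)ethyl (E)-7-acetoxy-2-diazo-6-methylhept-5-enoate
Conditions: 4-acetamidobenzenesulfonyl azide (1.2 equiv), DBU (1.5 equiv), MeCN, 0 °C to rt
Reagents that add atoms: 4-acetamidobenzenesulfonyl azide, CC(=O)Nc1ccc(cc1)S(=O)(=O)N=[N+]=[N-]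
Why: Regitz deacylative diazo transfer, in which the enolate adds to the azide terminus and the adduct fragments with passage of the acetyl group to the sulfonamide nitrogen, should leave the alpha-alkyl alpha-diazo ester with both ester types intact.

Step 10
Reactants: 6 (E)-3-methylhex-2-en-5-yn-1-yl acetate (1.5 equiv); 14 2-(trimethylsilyl)ethyl (E)-7-acetoxy-2-diazo-6-methylhept-5-enoate
Product: 15 2-(trimethylsilyl)ethyl (aS,6E)-8-acetoxy-2-[(E)-5-acetoxy-4-methylpent-3-en-1-yl]-6-methylocta-2,3,6-trienoate
Conditions: CuI (10 mol %), 1-(N,N'-dicyclohexylcarbamimidoyl)-N-(2,6-diisopropylphenyl)piperidine-2-carboxamide hydrobromide (10 mol %; the enantiomer that gives 15), CH2Cl2, 30 °C, 14 added by syringe pump over 6 h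
Reagents that add atoms: none
Why: The copper acetylide of 6 captures diazo ester 14 with loss of N2 to give an alkynyl copper carbene, migration of the alkynyl group onto the carbene carbon forms the C3–C4 bond as a propargyl/allenyl copper species, and the chiral guanidinium hands a proton to C5 to release the allenoate. The closest known reaction is the enantioselective coupling of alpha-alkyl alpha-diazo esters with terminal alkyl alkynes under monovalent copper and a chiral guanidinium salt, which gives 2,4-disubstituted 2,3-allenoates; a skipped enyne is only a new member of that alkyne class. No ring is closed in this step. The new stereogenic element is the aS allene axis, fixed by the face of C5 to which the hydrogen-bonded guanidinium delivers the proton. The step needs protonation at C5 and not at C3 (allenoate, not 3-alkynoate), acetylide capture faster than the 1,2-hydride shift of the carbene, and no drift of the doubly allylic methylene next to C5 into conjugation. These are secured by the proton-shuttle catalyst, by slow addition of 14 into excess 6, by the two-carbon tether that rules out intramolecular cyclopropanation, and by the absence of free amine base.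

Step 11
Reactants: 15 2-(trimethylsilyl)ethyl (aS,6E)-8-acetoxy-2-[(E)-5-acetoxy-4-methylpent-3-en-1-yl]-6-methylocta-2,3,6-trienoate
Product: 17 (aS,6E)-8-acetoxy-2-[(E)-5-acetoxy-4-methylpent-3-en-1-yl]-6-methylocta-2,3,6-trienoic acid, via tetrabutylammonium allenoate 16 (not isolated)
Conditions: Bu4NF (1.5 equiv), THF, 0 °C, 30 min; then cold 0.5 M HCl
Reagents that add atoms: none
Why: Fluoride attacks silicon and the 2-silylethyl group fragments to ethylene and fluorotrimethylsilane (beta-elimination of a 2-(trimethylsilyl)ethyl ester), an unmasking established for allenoates; the carboxylate so formed resists gamma-deprotonation, so the axis should persist, and brief exposure at 0 °C spares the acetates.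

Step 12
Reactants: 17 (aS,6E)-8-acetoxy-2-[(E)-5-acetoxy-4-methylpent-3-en-1-yl]-6-methylocta-2,3,6-trienoic acid
Product: 18 (S)-5-[(E)-4-acetoxy-2-methylbut-2-en-1-yl]-3-[(E)-5-acetoxy-4-methylpent-3-en-1-yl]furan-2(5H)-one (CNP0412896.2)
Conditions: AgNO3 (10 mol %), acetone, rt, dark
Reagents that add atoms: none
Why: Silver-catalysed cycloisomerisation of an allenic acid: monovalent silver activates the C4–C5 π bond, the carboxyl oxygen adds to C5 in a 5-endo-trig closure and protodemetalation places hydrogen at C4; the oxygen can reach only the C5 lobe on its own side of the axis, so aS is translated into 5S.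

**Compound list**

1 | prenyl acetate (3-methylbut-2-en-1-yl acetate) | CC(C)=CCOC(C)=O | starting material
2 | (E)-4-hydroxy-3-methylbut-2-en-1-yl acetate | OC/C(C)=C/COC(C)=O | intermediate
3 | (E)-4-bromo-3-methylbut-2-en-1-yl acetate | BrC/C(C)=C/COC(C)=O | intermediate
4 | trimethylsilylacetylene | C#C[Si](C)(C)C | starting material
5 | (E)-3-methyl-6-(trimethylsilyl)hex-2-en-5-yn-1-yl acetate | C[Si](C)(C)C#CC/C(C)=C/COC(C)=O | intermediate
6 | (E)-3-methylhex-2-en-5-yn-1-yl acetate | C#CC/C(C)=C/COC(C)=O | intermediate
7 | 5-bromo-2-methylpent-2-ene | CC(C)=CCCBr | starting material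
8 | (E)-5-bromo-2-methylpent-2-en-1-ol | BrCC/C=C(\C)CO | intermediate
9 | (E)-5-bromo-2-methylpent-2-en-1-yl acetate | BrCC/C=C(\C)COC(C)=O | intermediate
10 | tert-butyl acetoacetate | CC(=O)CC(=O)OC(C)(C)C | starting material
11 | 2-(trimethylsilyl)ethanol | C[Si](C)(C)CCO | starting material
12 | 2-(trimethylsilyl)ethyl acetoacetate | CC(=O)CC(=O)OCC[Si](C)(C)C | intermediate
13 | 2-(trimethylsilyl)ethyl (E)-7-acetoxy-2-acetyl-6-methylhept-5-enoate (racemic at C2) | CC(=O)C(CC/C=C(\C)COC(C)=O)C(=O)OCC[Si](C)(C)C | intermediate
14 | 2-(trimethylsilyl)ethyl (E)-7-acetoxy-2-diazo-6-methylhept-5-enoate | C[Si](C)(C)CCOC(=O)C(=[N+]=[N-])CC/C=C(\C)COC(C)=O | intermediate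
15 | 2-(trimethylsilyl)ethyl (aS,6E)-8-acetoxy-2-[(E)-5-acetoxy-4-methylpent-3-en-1-yl]-6-methylocta-2,3,6-trienoate | C[Si](C)(C)CCOC(=O)C(CC/C=C(\C)COC(C)=O)=[C@@]=C([H])C/C(C)=C/COC(C)=O | intermediate
16 | tetrabutylammonium (aS,6E)-8-acetoxy-2-[(E)-5-acetoxy-4-methylpent-3-en-1-yl]-6-methylocta-2,3,6-trienoate | CCCC[N+](CCCC)(CCCC)CCCC.[O-]C(=O)C(CC/C=C(\C)COC(C)=O)=[C@@]=C([H])C/C(C)=C/COC(C)=O | intermediate
17 | (aS,6E)-8-acetoxy-2-[(E)-5-acetoxy-4-methylpent-3-en-1-yl]-6-methylocta-2,3,6-trienoic acid | OC(=O)C(CC/C=C(\C)COC(C)=O)=[C@@]=C([H])C/C(C)=C/COC(C)=O | intermediate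
18 | (S)-5-[(E)-4-acetoxy-2-methylbut-2-en-1-yl]-3-[(E)-5-acetoxy-4-methylpent-3-en-1-yl]furan-2(5H)-one | CC(=O)OC/C=C(\C)C[C@H]1C=C(CC/C=C(\C)COC(C)=O)C(=O)O1 | target

**Step count and risks**

Total steps: 12. Longest linear sequence: 7 steps (steps 5, 6, 8, 9, 10, 11, 12; the alkyne branch, steps 1 to 4 then 10 to 12, is equally long).

Step 10. The protonation that fixes the axis may discriminate poorly between the two faces of C5 for a skipped-enyne alkyne, leaving an allenoate of low enantiomeric purity even if the coupling itself proceeds. Fallback: setting out from 6 and 14, the same union is run without chiral control (CuI, catalytic Et3N, MeCN, slow addition), which should give the racemic 2-(trimethylsilyl)ethyl allenoate F1. Preparative chromatography on a cellulose tris(3,5-dimethylphenylcarbamate) phase then separates the antipodes, and the unwanted (aR)-allenoate F2 is set aside. The aS antipode is compound 15, where the route resumes before step 11. The axis is then obtained by resolution and not by catalyst control.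

Step 11. Fluoride may act as a base toward the ester before it attacks silicon, removing the hydrogen at C5 and so eroding the axis or moving the cumulene into conjugation with the neighbouring olefin; prolonged exposure may also strip an acetate. Fallback: the free acid is bypassed. Setting out from 9 and 10, alkylation (K2CO3, NaI, acetone) should give tert-butyl (E)-7-acetoxy-2-acetyl-6-methylhept-5-enoate F3. Deacylative diazo transfer then gives the tert-butyl diazo ester F4, and coupling with 6 under the conditions of step 10 gives the tert-butyl (aS)-allenoate F5. AuCl3 (5 mol %, CH2Cl2, rt) is known to close tert-butyl allenoates directly to butenolides. The ester carbonyl oxygen adds to the gold-activated C4–C5 bond and the tert-butyl group leaves as isobutene, under non-basic conditions and with the same geometric constraint on O1–C5 bond formation. The route is re-entered at the target 18.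

Step 3. The copper acetylide may attack the internal allylic carbon (SN2' course), or carbonate may move the skipped enyne of the product into conjugation. Fallback: setting out from 3, a Stille coupling with tributyl(trimethylsilylethynyl)stannane (Pd2(dba)3, tri(2-furyl)phosphine, THF, rt) joins the same two carbons under base-free conditions. It runs through a π-allyl complex of palladium, formed from the zerovalent catalyst, and the stannane couples at the unsubstituted terminus. This gives 5 directly, where the route resumes before step 4, and no compound outside the list is made (entry F0).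

**Further compounds**

F1 | step 10 | racemic 2-(trimethylsilyl)ethyl (6E)-8-acetoxy-2-[(E)-5-acetoxy-4-methylpent-3-en-1-yl]-6-methylocta-2,3,6-trienoate | C[Si](C)(C)CCOC(=O)C(CC/C=C(\C)COC(C)=O)=C=CC/C(C)=C/COC(C)=O
F2 | step 10 | 2-(trimethylsilyl)ethyl (aR,6E)-8-acetoxy-2-[(E)-5-acetoxy-4-methylpent-3-en-1-yl]-6-methylocta-2,3,6-trienoate | C[Si](C)(C)CCOC(=O)C(CC/C=C(\C)COC(C)=O)=[C@]=C([H])C/C(C)=C/COC(C)=O
F3 | step 11 | tert-butyl (E)-7-acetoxy-2-acetyl-6-methylhept-5-enoate | CC(=O)C(CC/C=C(\C)COC(C)=O)C(=O)OC(C)(C)C
F4 | step 11 | tert-butyl (E)-7-acetoxy-2-diazo-6-methylhept-5-enoate | CC(C)(C)OC(=O)C(=[N+]=[N-])CC/C=C(\C)COC(C)=O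
F5 | step 11 | tert-butyl (aS,6E)-8-acetoxy-2-[(E)-5-acetoxy-4-methylpent-3-en-1-yl]-6-methylocta-2,3,6-trienoate | CC(C)(C)OC(=O)C(CC/C=C(\C)COC(C)=O)=[C@@]=C([H])C/C(C)=C/COC(C)=O
F0 | step 3 | none | none
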